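**Retrosynthetic overview**
- Target 19 ⇐ tert-butyl ester cleavage, thioester → aldehyde, diacetylation of a cis-2,3-diol (15).
- Diol 15 ⇐ C2 enolate hydroxylation, then equatorial hydride delivery to the C3 ketone of bicyclic β-keto thioester 12.
- 12 ⇐ one enantioselective oxidative bicyclization of achiral all-E polyene 11: ring A first (C4–C5), then ring B (C9–C10); sets C4, C5, C9, C10.
- 11 ⇐ γ-alkylation of the dianion of S-ethyl 2-methyl-3-oxobutanethioate (9) with 12-bromofarnesoate 6, made from farnesol (1).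

Assumption 1: labdane numbering is used for the bicyclic compounds (decalin C1–C10; C18 methyl and C19 on C4; C20 methyl on C10; C17 methyl on C8; side chain C11–C16 on C9 with C15 the carboxyl carbon).
Assumption 2: the sense of induction of step 7 cannot be predicted with confidence; the phosphate enantiomer that furnishes 12 is the one used.

**Step 1**
Reactants: 1 (2E,6E)-farnesol
Product: 3 (2E,6E)-farnesoic acid, via (2E,6E)-farnesal 2 (not isolated)
Conditions: TEMPO (10 mol%), PhI(OAc)2, CH2Cl2, rt; then NaClO2, NaH2PO4, 2-methyl-2-butene, t-BuOH/H2O, 0 °C to rt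
Reagents that add atoms: sodium chlorite, [Na+].[O-]Cl=O
Why: Oxoammonium (TEMPO) oxidation of the allylic alcohol followed by Pinnick oxidation gives the acid without touching the trisubstituted alkenes or the 2E geometry; no stereocentre is formed.

**Step 2**
Reactants: 3 (2E,6E)-farnesoic acid
Product: 4 tert-butyl (2E,6E)-3,7,11-trimethyldodeca-2,6,10-trienoate
Conditions: Cl3CC(=NH)O-t-Bu, CH2Cl2/cyclohexane, rt (no added acid)
Reagents that add atoms: tert-butyl 2,2,2-trichloroacetimidate, CC(C)(C)OC(=N)C(Cl)(Cl)Cl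
Why: Imidate esterification, promoted by the substrate acid itself, installs an ester that survives all later base, hydride and oxidation steps and can be removed last without touching acetates.

**Step 3**
Reactants: 4 tert-butyl (2E,6E)-3,7,11-trimethyldodeca-2,6,10-trienoate
Product: 5 tert-butyl (2E,6E,10E)-12-hydroxy-3,7,11-trimethyldodeca-2,6,10-trienoate
Conditions: SeO2 (0.3 equiv), t-BuOOH, salicylic acid (10 mol%), CH2Cl2, 0 °C to rt
Reagents that add atoms: selenium dioxide, O=[Se]=O; tert-butyl hydroperoxide, CC(C)(C)OO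
Why: Riley allylic oxidation (ene reaction then [2,3]-shift) attacks the most electron-rich terminal isopropylidene at its E-methyl, while the enoate alkene is deactivated; the E-allylic alcohol results.

**Step 4**
Reactants: 5 tert-butyl (2E,6E,10E)-12-hydroxy-3,7,11-trimethyldodeca-2,6,10-trienoate
Product: 6 tert-butyl (2E,6E,10E)-12-bromo-3,7,11-trimethyldodeca-2,6,10-trienoate
Conditions: CBr4, PPh3, CH2Cl2, 0 °C
Reagents that add atoms: carbon tetrabromide, BrC(Br)(Br)Br
Why: Appel reaction converts the primary allylic alcohol to the bromide under neutral conditions with retention of alkene geometry.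

**Step 5**
Reactants: 7 S-ethyl propanethioate; 8 1-acetyl-1H-benzotriazole
Product: 9 S-ethyl 2-methyl-3-oxobutanethioate
Conditions: MgBr2·OEt2, i-Pr2NEt, CH2Cl2, rt
Reagents that add atoms: none
Why: Soft-enolisation crossed Claisen condensation: the magnesium thioester enolate is C-acylated and the product is held as a chelate, which prevents double acylation.

**Step 6**
Reactants: 9 S-ethyl 2-methyl-3-oxobutanethioate; 6 tert-butyl (2E,6E,10E)-12-bromo-3,7,11-trimethyldodeca-2,6,10-trienoate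
Product: 11 tert-butyl (2E,6E,10E)-16-(ethylsulfanyl)-3,7,11,15-tetramethyl-14,16-dioxohexadeca-2,6,10-trienoate, via thioester dilithium dianion 10 (not isolated)
Conditions: lithium diisopropylamide (2.1 equiv), THF, −78 to 0 °C; then 6, −78 to 0 °C; AcOH quench
Reagents that add atoms: none
Why: Dianion γ-alkylation of the acetoacetate type: the more reactive terminal carbanion displaces the primary allylic bromide (SN2), giving the achiral all-E cyclization substrate.

**Step 7**
Reactants: 11 tert-butyl (2E,6E,10E)-16-(ethylsulfanyl)-3,7,11,15-tetramethyl-14,16-dioxohexadeca-2,6,10-trienoate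
Product: 12 tert-butyl (4S,5S,9R,10S,13E)-19-(ethylsulfanyl)-3,19-dioxolabda-7,13-dien-15-oate
Conditions: TRIP tetrabutylammonium phosphate (10 mol%; enantiomer chosen for the 4S,5S,9R,10S product), (4-BrC6H4)3N (10 mol%), n-Bu4NPF6 (0.1 M), CH2Cl2, graphite anode, graphite cathode, undivided cell, constant current (about 2.2 F/mol), −20 °C
Reagents that add atoms: none
Why: Proposed new method: phosphate-gated electro-oxidative radical–polar crossover polyene bicyclization. The chiral phosphate hydrogen-bonds the enol O–H of 11, so only this complex is oxidised (concerted proton-coupled electron transfer) by the anodically formed triarylaminium, which is too weak to oxidise the keto form or the trisubstituted alkenes. The C4 radical, still hydrogen-bonded to the chiral phosphoric acid, attacks C5 (6-endo, chair, planar thioester axial and methyl equatorial), and this facial choice sets the absolute configuration. The C10 radical (or its cation after oxidation) closes ring B through a second chair to the trans-decalin with the C9 chain equatorial. The C8 radical is oxidised to the cation and loses H-7 (E1, endocyclic alkene), and the acid is reduced to H2 at the cathode, which regenerates the phosphate. Closest known reaction types: the Mn(OAc)3/Cu(OAc)2 oxidative free-radical polyene cyclization of α-methyl β-keto esters (same ring closures and relative configuration, racemic) and chiral-phosphate proton-coupled electron-transfer radical cyclizations.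

**Step 8**
Reactants: 12 tert-butyl (4S,5S,9R,10S,13E)-19-(ethylsulfanyl)-3,19-dioxolabda-7,13-dien-15-oate
Product: 14 tert-butyl (2S,4S,5S,9R,10S,13E)-19-(ethylsulfanyl)-2-hydroxy-3,19-dioxolabda-7,13-dien-15-oate, via potassium C2-enolate 13 (not isolated)
Conditions: KN(SiMe3)2 (1.1 equiv), THF, −78 °C; then racemic 2-(phenylsulfonyl)-3-phenyloxaziridine, −78 °C; AcOH quench
Reagents that add atoms: 2-(phenylsulfonyl)-3-phenyloxaziridine, O=S(=O)(c1ccccc1)N1OC1c1ccccc1
Why: Davis enolate hydroxylation: C2 is the only enolisable position of the C3 ketone, and the oxidant attacks the face opposite the axial C10 methyl and axial C4 thioester, giving the equatorial 2-hydroxyl (2S).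

**Step 9**
Reactants: 14 tert-butyl (2S,4S,5S,9R,10S,13E)-19-(ethylsulfanyl)-2-hydroxy-3,19-dioxolabda-7,13-dien-15-oate
Product: 15 tert-butyl (2S,3R,4S,5S,9R,10S,13E)-19-(ethylsulfanyl)-2,3-dihydroxy-19-oxolabda-7,13-dien-15-oate
Conditions: LiBH(s-Bu)3 (2.5 equiv), THF, −78 °C; AcOH quench
Reagents that add atoms: none
Why: Bulky-hydride (Selectride) reduction: axial approach is blocked by the syn-axial H-1 and H-5, so hydride enters equatorially and gives the axial 3-alcohol cis to the 2-hydroxyl (3R); the hindered thioester and the β,β-disubstituted enoate are inert at −78 °C.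

**Step 10**
Reactants: 15 tert-butyl (2S,3R,4S,5S,9R,10S,13E)-19-(ethylsulfanyl)-2,3-dihydroxy-19-oxolabda-7,13-dien-15-oate
Product: 16 tert-butyl (2S,3R,4S,5S,9R,10S,13E)-2,3-diacetoxy-19-(ethylsulfanyl)-19-oxolabda-7,13-dien-15-oate
Conditions: Ac2O, DMAP, pyridine, CH2Cl2, rt to 40 °C
Reagents that add atoms: acetic anhydride, CC(=O)OC(C)=O
Why: DMAP-catalysed acyl transfer esterifies both hydroxyls, including the hindered axial one; any 2→3 acetyl migration is irrelevant because both end as acetates.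

**Step 11**
Reactants: 16 tert-butyl (2S,3R,4S,5S,9R,10S,13E)-2,3-diacetoxy-19-(ethylsulfanyl)-19-oxolabda-7,13-dien-15-oate
Product: 17 tert-butyl (2S,3R,4S,5S,9R,10S,13E)-2,3-diacetoxy-19-oxolabda-7,13-dien-15-oate
Conditions: Et3SiH, Pd/C (10 wt% Pd, 15 mol%), acetone, rt
Reagents that add atoms: none
Why: Fukuyama reduction: zerovalent palladium inserts into the acyl–sulfur bond and the silane delivers hydride, giving the aldehyde directly while esters, acetates and alkenes are untouched.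

**Step 12**
Reactants: 17 tert-butyl (2S,3R,4S,5S,9R,10S,13E)-2,3-diacetoxy-19-oxolabda-7,13-dien-15-oate
Product: 19 (2S,3R,4S,5S,9R,10S,13E)-2,3-diacetoxy-19-oxolabda-7,13-dien-15-oic acid, via trimethylsilyl ester 18 (not isolated)
Conditions: TMSOTf, 2,6-lutidine, CH2Cl2, 0 °C; then H2O (pH 4 buffer)
Reagents that add atoms: none
Why: Silyl-triflate tert-butyl ester cleavage (loss of isobutene, silyl ester hydrolysed on work-up) is non-protic, so the trisubstituted 7-ene, the acetates and the non-enolisable aldehyde survive.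

**Compound list**
1 | (2E,6E)-farnesol | CC(C)=CCC/C(C)=C/CC/C(C)=C/CO | starting material
2 | (2E,6E)-farnesal | CC(C)=CCC/C(C)=C/CC/C(C)=C/C=O | intermediate
3 | (2E,6E)-farnesoic acid | CC(C)=CCC/C(C)=C/CC/C(C)=C/C(=O)O | intermediate
4 | tert-butyl (2E,6E)-3,7,11-trimethyldodeca-2,6,10-trienoate | CC(C)=CCC/C(C)=C/CC/C(C)=C/C(=O)OC(C)(C)C | intermediate
5 | tert-butyl (2E,6E,10E)-12-hydroxy-3,7,11-trimethyldodeca-2,6,10-trienoate | OC/C(C)=C/CC/C(C)=C/CC/C(C)=C/C(=O)OC(C)(C)C | intermediate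
6 | tert-butyl (2E,6E,10E)-12-bromo-3,7,11-trimethyldodeca-2,6,10-trienoate | BrC/C(C)=C/CC/C(C)=C/CC/C(C)=C/C(=O)OC(C)(C)C | intermediate
7 | S-ethyl propanethioate | CCSC(=O)CC | starting material
8 | 1-acetyl-1H-benzotriazole | CC(=O)n1nnc2ccccc12 | starting material
9 | S-ethyl 2-methyl-3-oxobutanethioate (racemic, epimerisable) | CCSC(=O)C(C)C(C)=O | intermediate
10 | dilithium dianion of 9 (C2 and C4 carbanion/enolate) | [Li+].[Li+].CCSC(=O)[C-](C)C(=O)[CH2-] | intermediate
11 | tert-butyl (2E,6E,10E)-16-(ethylsulfanyl)-3,7,11,15-tetramethyl-14,16-dioxohexadeca-2,6,10-trienoate (C15 epimerisable) | CCSC(=O)C(C)C(=O)CC/C(C)=C/CC/C(C)=C/CC/C(C)=C/C(=O)OC(C)(C)C | intermediate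
12 | tert-butyl (4S,5S,9R,10S,13E)-19-(ethylsulfanyl)-3,19-dioxolabda-7,13-dien-15-oate (trans-decalin; C4 thioester axial, cis to the C10 methyl; C9 chain equatorial) | O=C1CC[C@@]2(C)[C@H](CC/C(C)=C/C(=O)OC(C)(C)C)C(C)=CC[C@@H]2[C@]1(C)C(=O)SCC | intermediate
13 | potassium C2(3)-enolate of 12 | [K+].[O-]C1=CC[C@@]2(C)[C@H](CC/C(C)=C/C(=O)OC(C)(C)C)C(C)=CC[C@@H]2[C@]1(C)C(=O)SCC | intermediate
14 | tert-butyl (2S,4S,5S,9R,10S,13E)-19-(ethylsulfanyl)-2-hydroxy-3,19-dioxolabda-7,13-dien-15-oate (2-OH equatorial, trans to the C10 methyl) | O[C@H]1C[C@@]2(C)[C@H](CC/C(C)=C/C(=O)OC(C)(C)C)C(C)=CC[C@@H]2[C@](C)(C(=O)SCC)C1=O | intermediate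
15 | tert-butyl (2S,3R,4S,5S,9R,10S,13E)-19-(ethylsulfanyl)-2,3-dihydroxy-19-oxolabda-7,13-dien-15-oate (cis-diol; 3-OH axial) | O[C@H]1C[C@@]2(C)[C@H](CC/C(C)=C/C(=O)OC(C)(C)C)C(C)=CC[C@@H]2[C@](C)(C(=O)SCC)[C@H]1O | intermediate
16 | tert-butyl (2S,3R,4S,5S,9R,10S,13E)-2,3-diacetoxy-19-(ethylsulfanyl)-19-oxolabda-7,13-dien-15-oate | CC(=O)O[C@H]1C[C@@]2(C)[C@H](CC/C(C)=C/C(=O)OC(C)(C)C)C(C)=CC[C@@H]2[C@](C)(C(=O)SCC)[C@H]1OC(C)=O | intermediate
17 | tert-butyl (2S,3R,4S,5S,9R,10S,13E)-2,3-diacetoxy-19-oxolabda-7,13-dien-15-oate | CC(=O)O[C@H]1C[C@@]2(C)[C@H](CC/C(C)=C/C(=O)OC(C)(C)C)C(C)=CC[C@@H]2[C@](C)(C=O)[C@H]1OC(C)=O | intermediate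
18 | trimethylsilyl (2S,3R,4S,5S,9R,10S,13E)-2,3-diacetoxy-19-oxolabda-7,13-dien-15-oate | CC(=O)O[C@H]1C[C@@]2(C)[C@H](CC/C(C)=C/C(=O)O[Si](C)(C)C)C(C)=CC[C@@H]2[C@](C)(C=O)[C@H]1OC(C)=O | intermediate
19 | (2S,3R,4S,5S,9R,10S,13E)-2,3-diacetoxy-19-oxolabda-7,13-dien-15-oic acid (CNP0273594.1) | CC(=O)O[C@H]1C[C@@]2(C)[C@H](CC/C(C)=C/C(=O)O)C(C)=CC[C@@H]2[C@](C)(C=O)[C@H]1OC(C)=O | target

**Step count**
Total steps: 12. Longest linear sequence: 11 (steps 1–4 and 6–12; step 5 is a one-step side branch).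

**Three steps most likely to fail**

*Step 7 (the new bicyclization).* Risks: low enantioselectivity if the radical leaves the chiral acid before ring closure; 8(17)- or 8-ene regioisomers from the C8 cation; 5-exo capture of the C8 radical by the enoate if its oxidation is slow.
Fallback (known chemistry; sets out from 6, returns at 14): the stereochemistry is relayed from a C2 oxygen installed by organocatalysis before a classical racemic-type cyclization.
- Bromide 6 is alkylated with lithiated N-ethylidenecyclohexanamine (lithium diisopropylamide, THF, −78 to 0 °C) to give tert-butyl (2E,6E,10E)-14-(cyclohexylimino)-3,7,11-trimethyltetradeca-2,6,10-trienoate F1. Aqueous oxalic acid in the same flask hydrolyses it to tert-butyl (2E,6E,10E)-3,7,11-trimethyl-14-oxotetradeca-2,6,10-trienoate F2.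
- Enamine-catalysed α-benzoyloxylation (dibenzoyl peroxide, (S)-2-(triphenylmethyl)pyrrolidine 10 mol%, hydroquinone, THF, 0 °C) sets the first stereocentre (the future C2, S) in tert-butyl (2E,6E,10E,13S)-13-(benzoyloxy)-3,7,11-trimethyl-14-oxotetradeca-2,6,10-trienoate F3.
- Aldol addition of the lithium enolate of 7 (lithium diisopropylamide, THF, −78 °C) gives tert-butyl (2E,6E,10E,13S)-13-(benzoyloxy)-16-(ethylsulfanyl)-14-hydroxy-3,7,11,15-tetramethyl-16-oxohexadeca-2,6,10-trienoate F4 as a diastereomer mixture. Dess–Martin oxidation converts it to tert-butyl (2E,6E,10E,13S)-13-(benzoyloxy)-16-(ethylsulfanyl)-3,7,11,15-tetramethyl-14,16-dioxohexadeca-2,6,10-trienoate F5.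
- Mn(OAc)3·2H2O and Cu(OAc)2·H2O in AcOH at rt close both rings. The benzoate sits equatorial in the chair and relays its configuration to C4, C5, C9 and C10, and divalent copper converts the C8 radical to the exocyclic alkene, giving tert-butyl (2S,4S,5S,9R,10S,13E)-2-(benzoyloxy)-19-(ethylsulfanyl)-3,19-dioxolabda-8(17),13-dien-15-oate F6.
- Hydrogen-atom-transfer isomerization with Co(salen)Cl (salen = N,N'-bis(3,5-di-tert-butylsalicylidene)ethane-1,2-diaminate, trivalent cobalt, 3 mol%) and PhSiH3 in benzene moves the alkene into the ring, giving tert-butyl (2S,4S,5S,9R,10S,13E)-2-(benzoyloxy)-19-(ethylsulfanyl)-3,19-dioxolabda-7,13-dien-15-oate F7. The same isomerization also converges any 8(17)-ene formed in the main step 7.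
- K2CO3 in MeOH at 0 °C removes the activated α-keto benzoate to give 14.

*Step 9 (C3 reduction).* Risk: hydride enters axially and gives the trans-diol, or the thioester is attacked.
Fallback (sets out from 14, returns at 16): reagent control replaces substrate control.
- 14 is acetylated (Ac2O, DMAP, pyridine) to tert-butyl (2S,4S,5S,9R,10S,13E)-2-acetoxy-19-(ethylsulfanyl)-3,19-dioxolabda-7,13-dien-15-oate F8.
- Corey–Bakshi–Shibata reduction with (R)-2-methyl-CBS-oxazaborolidine (20 mol%) and catecholborane in toluene at −78 to −40 °C treats the quaternary C4 side as the large group and delivers hydride to the face bearing the C10 methyl. The product is tert-butyl (2S,3R,4S,5S,9R,10S,13E)-2-acetoxy-19-(ethylsulfanyl)-3-hydroxy-19-oxolabda-7,13-dien-15-oate F9.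
- Acetylation (Ac2O, DMAP) gives 16.

*Step 11 (Fukuyama reduction).* Risk: the quaternary, axial thioester may resist oxidative addition or decarbonylate.
Fallback (sets out from 15, returns at 17): the aldehyde is reached through the alcohol instead.
- LiBH4 in THF at 0 °C to rt reduces only the thioester of 15 (the tert-butyl enoate is inert), giving tert-butyl (2S,3R,4R,5S,9R,10S,13E)-2,3,19-trihydroxylabda-7,13-dien-15-oate F10.
- TEMPO/PhI(OAc)2 in CH2Cl2 oxidises the primary alcohol selectively to tert-butyl (2S,3R,4S,5S,9R,10S,13E)-2,3-dihydroxy-19-oxolabda-7,13-dien-15-oate F11.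
- Ac2O, DMAP and pyridine acetylate the diol to give 17.

**Further compounds**
F1 | step 7 | tert-butyl (2E,6E,10E)-14-(cyclohexylimino)-3,7,11-trimethyltetradeca-2,6,10-trienoate | C1CCCCC1N=CCC/C(C)=C/CC/C(C)=C/CC/C(C)=C/C(=O)OC(C)(C)C
F2 | step 7 | tert-butyl (2E,6E,10E)-3,7,11-trimethyl-14-oxotetradeca-2,6,10-trienoate | O=CCC/C(C)=C/CC/C(C)=C/CC/C(C)=C/C(=O)OC(C)(C)C
F3 | step 7 | tert-butyl (2E,6E,10E,13S)-13-(benzoyloxy)-3,7,11-trimethyl-14-oxotetradeca-2,6,10-trienoate | O=C[C@@H](OC(=O)c1ccccc1)C/C(C)=C/CC/C(C)=C/CC/C(C)=C/C(=O)OC(C)(C)C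
F4 | step 7 | tert-butyl (2E,6E,10E,13S)-13-(benzoyloxy)-16-(ethylsulfanyl)-14-hydroxy-3,7,11,15-tetramethyl-16-oxohexadeca-2,6,10-trienoate (C14/C15 diastereomer mixture) | CCSC(=O)C(C)C(O)[C@@H](OC(=O)c1ccccc1)C/C(C)=C/CC/C(C)=C/CC/C(C)=C/C(=O)OC(C)(C)C
F5 | step 7 | tert-butyl (2E,6E,10E,13S)-13-(benzoyloxy)-16-(ethylsulfanyl)-3,7,11,15-tetramethyl-14,16-dioxohexadeca-2,6,10-trienoate | CCSC(=O)C(C)C(=O)[C@@H](OC(=O)c1ccccc1)C/C(C)=C/CC/C(C)=C/CC/C(C)=C/C(=O)OC(C)(C)C
F6 | step 7 | tert-butyl (2S,4S,5S,9R,10S,13E)-2-(benzoyloxy)-19-(ethylsulfanyl)-3,19-dioxolabda-8(17),13-dien-15-oate | O=C(O[C@H]1C[C@@]2(C)[C@H](CC/C(C)=C/C(=O)OC(C)(C)C)C(=C)CC[C@@H]2[C@](C)(C(=O)SCC)C1=O)c1ccccc1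
F7 | step 7 | tert-butyl (2S,4S,5S,9R,10S,13E)-2-(benzoyloxy)-19-(ethylsulfanyl)-3,19-dioxolabda-7,13-dien-15-oate | O=C(O[C@H]1C[C@@]2(C)[C@H](CC/C(C)=C/C(=O)OC(C)(C)C)C(C)=CC[C@@H]2[C@](C)(C(=O)SCC)C1=O)c1ccccc1
F8 | step 9 | tert-butyl (2S,4S,5S,9R,10S,13E)-2-acetoxy-19-(ethylsulfanyl)-3,19-dioxolabda-7,13-dien-15-oate | CC(=O)O[C@H]1C[C@@]2(C)[C@H](CC/C(C)=C/C(=O)OC(C)(C)C)C(C)=CC[C@@H]2[C@](C)(C(=O)SCC)C1=O
F9 | step 9 | tert-butyl (2S,3R,4S,5S,9R,10S,13E)-2-acetoxy-19-(ethylsulfanyl)-3-hydroxy-19-oxolabda-7,13-dien-15-oate | CC(=O)O[C@H]1C[C@@]2(C)[C@H](CC/C(C)=C/C(=O)OC(C)(C)C)C(C)=CC[C@@H]2[C@](C)(C(=O)SCC)[C@H]1O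
F10 | step 11 | tert-butyl (2S,3R,4R,5S,9R,10S,13E)-2,3,19-trihydroxylabda-7,13-dien-15-oate | O[C@H]1C[C@@]2(C)[C@H](CC/C(C)=C/C(=O)OC(C)(C)C)C(C)=CC[C@@H]2[C@](C)(CO)[C@H]1O
F11 | step 11 | tert-butyl (2S,3R,4S,5S,9R,10S,13E)-2,3-dihydroxy-19-oxolabda-7,13-dien-15-oate | O[C@H]1C[C@@]2(C)[C@H](CC/C(C)=C/C(=O)OC(C)(C)C)C(C)=CC[C@@H]2[C@](C)(C=O)[C@H]1O
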